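## Plan

- **Enabling feature:** the ether oxygen between ring C (the 1,3-phenylene) and ring D (the methoxy-1,4-benzoquinone) is bound to quinone C-2. C-2 is the β-carbon of the enone C-2=C-3–C-4=O, so the aryl–O–quinone link is a vinylogous aryl ester and is cut first, back to a ring-C phenol and a 2-chloroquinone.
- **Further cuts:** the open chain is then cut at both CH2–CH2 bridges (as Wittig alkenes) and at the A–B diaryl ether (SNAr).
- **Chain assembly:** ring B and ring A are joined by SNAr on 4-fluorobenzonitrile, and ring C is added by Wittig at the ring-B aldehyde. The nitrile is reduced to the aldehyde, ring D is added as a tetramethoxybenzyl ylide, and one diimide reduction saturates both bridges while keeping the benzyl ether.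
- **Ring D and ring closure:** ring D goes from tetramethoxyarene to 2,5-dimethoxyquinone, 2-hydroxyquinone and 2-chloroquinone, and the ring-C silyl ether is then removed. The 18-membered macrocycle, the only ring made in the route, closes next, and debenzylation finishes the synthesis.
- **Stereochemistry:** there is none to set. The alkene geometries are erased by the reduction.

Key step: step 15

Assumption: the target SMILES has no stereodescriptor and the molecule has no stereocentre. The 18-membered cyclophane is taken to be conformationally mobile, so no enantiomer question arises. Quinone numbering throughout: C-1 (=O), C-2 (OAr, Cl, OH or OMe), C-3 (side chain), C-4 (=O), C-5 (OMe), C-6 (H).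

## Route

Step 1
Reactants: 1 3,4-dihydroxybenzaldehyde
Product: 2 4-(benzyloxy)-3-hydroxybenzaldehyde
Conditions: BnBr (1.0 equiv), NaHCO3, DMF, 40 °C
Reagents that add atoms: benzyl bromide, BrCc1ccccc1
Why: Williamson etherification in which only the more acidic 4-OH, conjugated with the para formyl group, is ionised by hydrogen carbonate, so one equivalent of halide should alkylate that oxygen selectively.

Step 2
Reactants: 2 4-(benzyloxy)-3-hydroxybenzaldehyde; 3 4-fluorobenzonitrile
Product: 4 4-[2-(benzyloxy)-5-formylphenoxy]benzonitrile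
Conditions: K2CO3, DMF, 120 °C
Reagents that add atoms: none
Why: SNAr displacement of fluoride para to the nitrile by the phenoxide of 2, with the nitrile serving as a latent aldehyde so that the two later olefination sites of the A–B unit stay distinguishable.

Step 3
Reactants: 5 3-hydroxybenzyl alcohol
Product: 6 (3-hydroxybenzyl)triphenylphosphonium bromide
Conditions: Ph3P·HBr, MeCN, reflux
Reagents that add atoms: triphenylphosphine hydrobromide, Br.c1ccc(cc1)P(c1ccccc1)c1ccccc1
Why: Acid-promoted substitution of a benzylic alcohol by triphenylphosphine gives the phosphonium salt directly and leaves the phenol untouched.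

Step 4
Reactants: 6 (3-hydroxybenzyl)triphenylphosphonium bromide
Product: 7 triphenyl[3-(triisopropylsilyloxy)benzyl]phosphonium bromide
Conditions: TIPSCl, imidazole, CH2Cl2, rt
Reagents that add atoms: triisopropylsilyl chloride, CC(C)[Si](Cl)(C(C)C)C(C)C
Why: Standard phenol silylation, with the bulky aryl TIPS ether chosen because it should survive ylide base, DIBAL-H, diimide, CAN, aqueous acid and oxalyl chloride yet fall to HF without any base.

Step 5
Reactants: 7 triphenyl[3-(triisopropylsilyloxy)benzyl]phosphonium bromide; 4 4-[2-(benzyloxy)-5-formylphenoxy]benzonitrile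
Product: 9 4-{2-(benzyloxy)-5-[2-(3-triisopropylsilyloxyphenyl)ethenyl]phenoxy}benzonitrile (E/Z mixture), via silyloxybenzylidene ylide 8 (not isolated)
Conditions: NaHMDS, THF, −78 → 0 °C; then 4, → rt
Reagents that add atoms: none
Why: Wittig olefination of the aryl aldehyde by a semi-stabilised benzylic ylide, to which the nitrile is inert, and the alkene geometry does not matter because step 10 saturates the bond.

Step 6
Reactants: 9 4-{2-(benzyloxy)-5-[2-(3-triisopropylsilyloxyphenyl)ethenyl]phenoxy}benzonitrile
Product: 11 4-{2-(benzyloxy)-5-[2-(3-triisopropylsilyloxyphenyl)ethenyl]phenoxy}benzaldehyde (E/Z mixture), via N-diisobutylaluminio imine 10 (not isolated)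
Conditions: DIBAL-H, CH2Cl2, −78 °C; then 1 M HCl, 0 °C
Reagents that add atoms: water, O
Why: DIBAL-H reduction of an aryl nitrile stops at the N-aluminated imine, which dilute acid hydrolyses to the aldehyde, while the alkene, benzyl ether and silyl ether are inert.

Step 7
Reactants: 12 1,2,4,5-tetramethoxybenzene
Product: 14 (2,3,5,6-tetramethoxyphenyl)methanol, via 2,3,5,6-tetramethoxyphenyllithium 13 (not isolated)
Conditions: n-BuLi, THF, 0 °C → rt; (CH2O)n, rt; H2O
Reagents that add atoms: formaldehyde (from paraformaldehyde), C=O
Why: Directed ortho-lithiation at a C–H flanked by two methoxy groups (the two free positions are equivalent), followed by hydroxymethylation of the aryllithium with formaldehyde.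

Step 8
Reactants: 14 (2,3,5,6-tetramethoxyphenyl)methanol
Product: 15 triphenyl(2,3,5,6-tetramethoxybenzyl)phosphonium bromide
Conditions: Ph3P·HBr, MeCN, reflux
Reagents that add atoms: triphenylphosphine hydrobromide, Br.c1ccc(cc1)P(c1ccccc1)c1ccccc1
Why: Same direct alcohol-to-phosphonium conversion as step 3, helped here by easy ionisation of the electron-rich benzylic alcohol, with phosphine capture expected to outrun Friedel–Crafts self-alkylation.

Step 9
Reactants: 15 triphenyl(2,3,5,6-tetramethoxybenzyl)phosphonium bromide; 11 4-{2-(benzyloxy)-5-[2-(3-triisopropylsilyloxyphenyl)ethenyl]phenoxy}benzaldehyde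
Product: 17 1-(benzyloxy)-2-{4-[2-(2,3,5,6-tetramethoxyphenyl)ethenyl]phenoxy}-4-[2-(3-triisopropylsilyloxyphenyl)ethenyl]benzene (E/Z mixture at both alkenes), via tetramethoxybenzylidene ylide 16 (not isolated)
Conditions: NaHMDS, THF, −78 → 0 °C; then 11, → rt
Reagents that add atoms: none
Why: Second Wittig olefination, in which the electron-rich and therefore reactive ylide should offset its two ortho methoxy groups, and the geometry is again irrelevant.

Step 10
Reactants: 17 the bis-stilbene
Product: 18 1-(benzyloxy)-2-{4-[2-(2,3,5,6-tetramethoxyphenyl)ethyl]phenoxy}-4-[2-(3-triisopropylsilyloxyphenyl)ethyl]benzene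
Conditions: TsNHNH2 (excess), NaOAc, DME/H2O, reflux
Reagents that add atoms: none
Why: Diimide reduction delivers hydrogen concertedly to both C=C bonds and, unlike hydrogenation over palladium, cannot hydrogenolyse the aryl benzyl ether or disturb the silyl ether.

Step 11
Reactants: 18 the saturated tetramethoxyarene
Product: 19 2,5-dimethoxy-3-R-1,4-benzoquinone, R = 2-{4-[2-(benzyloxy)-5-(3-triisopropylsilyloxyphenethyl)phenoxy]phenyl}ethyl
Conditions: CAN (2.2 equiv), MeCN/H2O, 0 °C
Reagents that add atoms: water, O
Why: CAN oxidative demethylation of a 1,4-dimethoxyarene, in which ring D is by far the most easily oxidised ring and its symmetry about the alkyl-C/H-C axis means either para pair gives the same quinone.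

Step 12
Reactants: 19 2,5-dimethoxy-3-R-1,4-benzoquinone
Product: 20 2-hydroxy-5-methoxy-3-R-1,4-benzoquinone (same R)
Conditions: 70% aq HClO4, 1,4-dioxane, rt
Reagents that add atoms: water, O
Why: Acid-catalysed hydrolysis of a vinylogous ester, in which the C-2 methoxy group is twisted out of conjugation by the neighbouring chain and exchanges with water faster than the C-5 methoxy group, the known selectivity of 3-alkyl-2,5-dimethoxybenzoquinones.

Step 13
Reactants: 20 2-hydroxy-5-methoxy-3-R-1,4-benzoquinone
Product: 21 2-chloro-5-methoxy-3-R-1,4-benzoquinone (same R)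
Conditions: (COCl)2, DMF (cat.), CH2Cl2, 0 °C → rt
Reagents that add atoms: oxalyl chloride, O=C(Cl)C(Cl)=O
Why: The hydroxyquinone is a vinylogous carboxylic acid, and the Vilsmeier-type chloroiminium salt converts it into the vinylogous acid chloride, as is known for hydroxyquinones and cyclic 1,3-dicarbonyl compounds.

Step 14
Reactants: 21 2-chloro-5-methoxy-3-R-1,4-benzoquinone
Product: 22 2-chloro-3-(2-{4-[2-(benzyloxy)-5-(3-hydroxyphenethyl)phenoxy]phenyl}ethyl)-5-methoxy-1,4-benzoquinone (seco chloroquinone, ring-C phenol free)
Conditions: HF·pyridine, THF, 0 °C → rt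
Reagents that add atoms: none
Why: Fluoride-driven cleavage of the aryl silyl ether in an acidic medium releases the neutral phenol, which should not add to the chloroquinone without base, and the benzyl ether and C–Cl bond are unaffected.

Step 15
Reactants: 22 seco chloroquinone with free ring-C phenol
Product: 24 O-benzyl ether of the target (18-membered macrocycle with the ring-C oxygen on quinone C-2), via caesium phenoxide 23 (not isolated)
Conditions: Cs2CO3, 4 Å MS, MeCN, rt, Ar, slow addition of 22 (final ca. 1 mM)
Reagents that add atoms: none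
Why: Carbonate ionises the only free phenol (ring C), and phenoxide 23 adds to C-2, the chlorine-bearing β-carbon of the C-2=C-3–C-4=O enone of ring D, giving a delocalised enolate that collapses with loss of chloride and restores the quinone. The closest known reaction is the bimolecular preparation of aryloxyquinones from phenols, carbonate base and haloquinones by addition–elimination, and macrocyclic diaryl ethers closed by intramolecular SNAr show that this kind of C–O bond formation tolerates ring closure. The single new ring closes in an 18-endo-trig sense (C-2 and C-3 both end up in the ring), which carries no stereoelectronic cost at this size because the two CH2CH2 hinges let the chain end reach the face of the planar quinone, and slow addition at high dilution favours it over oligomers. No stereocentre is created. Site selectivity is needed among C-2, C-5 and C-6: chloride is a far better leaving group than methoxide, C-5 is deactivated by its own oxygen lone pair, C-6 is the electron-rich α-carbon of the MeO–C-5=C-6–C-1=O vinylogous ester, and C-3 is blocked by the chain. The benzyl ether removes the ring-B oxygen as a competing nucleophile, and the sieves keep hydroxide from returning 22 to the hydroxyquinone.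

Step 16
Reactants: 24 O-benzyl ether of the target
Product: 26 target CNP0332646.0, via debenzylated hydroquinone 25 (not isolated)
Conditions: H2 (1 atm), Pd/C, EtOAc, rt; filter; air, rt
Reagents that add atoms: none
Why: Hydrogenolysis of the aryl benzyl ether also reduces the quinone to the robust hydroquinone 25, whose electron-rich ring is reoxidised by air (autoxidation, oxygen ending as water) while the simple ring-B phenol stays intact.

## Compound list

1 | 3,4-dihydroxybenzaldehyde | O=Cc1ccc(O)c(O)c1 | starting material
2 | 4-(benzyloxy)-3-hydroxybenzaldehyde | O=Cc1ccc(OCc2ccccc2)c(O)c1 | intermediate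
3 | 4-fluorobenzonitrile | N#Cc1ccc(F)cc1 | starting material
4 | 4-[2-(benzyloxy)-5-formylphenoxy]benzonitrile | N#Cc1ccc(cc1)Oc1cc(C=O)ccc1OCc1ccccc1 | intermediate
5 | 3-hydroxybenzyl alcohol | OCc1cccc(O)c1 | starting material
6 | (3-hydroxybenzyl)triphenylphosphonium bromide | [Br-].Oc1cccc(C[P+](c2ccccc2)(c2ccccc2)c2ccccc2)c1 | intermediate
7 | triphenyl[3-(triisopropylsilyloxy)benzyl]phosphonium bromide | [Br-].CC(C)[Si](Oc1cccc(C[P+](c2ccccc2)(c2ccccc2)c2ccccc2)c1)(C(C)C)C(C)C | intermediate
8 | ylide of 7 (not isolated) | CC(C)[Si](Oc1cccc(C=P(c2ccccc2)(c2ccccc2)c2ccccc2)c1)(C(C)C)C(C)C | intermediate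
9 | stilbene nitrile, E/Z mixture | N#Cc1ccc(cc1)Oc1cc(C=Cc2cccc(O[Si](C(C)C)(C(C)C)C(C)C)c2)ccc1OCc1ccccc1 | intermediate
10 | N-diisobutylaluminio imine of 9 (not isolated) | CC(C)C[Al](CC(C)C)N=Cc1ccc(cc1)Oc1cc(C=Cc2cccc(O[Si](C(C)C)(C(C)C)C(C)C)c2)ccc1OCc1ccccc1 | intermediate
11 | stilbene aldehyde, E/Z mixture | O=Cc1ccc(cc1)Oc1cc(C=Cc2cccc(O[Si](C(C)C)(C(C)C)C(C)C)c2)ccc1OCc1ccccc1 | intermediate
12 | 1,2,4,5-tetramethoxybenzene | COc1cc(OC)c(OC)cc1OC | starting material
13 | 2,3,5,6-tetramethoxyphenyllithium (not isolated) | [Li]c1c(OC)c(OC)cc(OC)c1OC | intermediate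
14 | (2,3,5,6-tetramethoxyphenyl)methanol | OCc1c(OC)c(OC)cc(OC)c1OC | intermediate
15 | triphenyl(2,3,5,6-tetramethoxybenzyl)phosphonium bromide | [Br-].COc1cc(OC)c(OC)c(C[P+](c2ccccc2)(c2ccccc2)c2ccccc2)c1OC | intermediate
16 | ylide of 15 (not isolated) | COc1cc(OC)c(OC)c(C=P(c2ccccc2)(c2ccccc2)c2ccccc2)c1OC | intermediate
17 | bis-stilbene, E/Z mixture at both alkenes | COc1cc(OC)c(OC)c(C=Cc2ccc(cc2)Oc2cc(C=Cc3cccc(O[Si](C(C)C)(C(C)C)C(C)C)c3)ccc2OCc2ccccc2)c1OC | intermediate
18 | saturated seco tetramethoxyarene | COc1cc(OC)c(OC)c(CCc2ccc(cc2)Oc2cc(CCc3cccc(O[Si](C(C)C)(C(C)C)C(C)C)c3)ccc2OCc2ccccc2)c1OC | intermediate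
19 | 2,5-dimethoxy-3-R-1,4-benzoquinone | COC1=CC(=O)C(OC)=C(CCc2ccc(cc2)Oc2cc(CCc3cccc(O[Si](C(C)C)(C(C)C)C(C)C)c3)ccc2OCc2ccccc2)C1=O | intermediate
20 | 2-hydroxy-5-methoxy-3-R-1,4-benzoquinone | COC1=CC(=O)C(O)=C(CCc2ccc(cc2)Oc2cc(CCc3cccc(O[Si](C(C)C)(C(C)C)C(C)C)c3)ccc2OCc2ccccc2)C1=O | intermediate
21 | 2-chloro-5-methoxy-3-R-1,4-benzoquinone | COC1=CC(=O)C(Cl)=C(CCc2ccc(cc2)Oc2cc(CCc3cccc(O[Si](C(C)C)(C(C)C)C(C)C)c3)ccc2OCc2ccccc2)C1=O | intermediate
22 | seco chloroquinone, ring-C phenol free, ring-B benzyl ether | COC1=CC(=O)C(Cl)=C(CCc2ccc(cc2)Oc2cc(ccc2OCc2ccccc2)CCc2cccc(O)c2)C1=O | intermediate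
23 | caesium phenoxide of 22 (not isolated) | [Cs+].COC1=CC(=O)C(Cl)=C(CCc2ccc(cc2)Oc2cc(ccc2OCc2ccccc2)CCc2cccc([O-])c2)C1=O | intermediate
24 | O-benzyl ether of the target | COC1=CC(=O)C2=C(CCc3ccc(cc3)Oc3cc(ccc3OCc3ccccc3)CCc3cccc(c3)O2)C1=O | intermediate
25 | debenzylated macrocyclic hydroquinone (not isolated) | COc1cc(O)c2c(CCc3ccc(cc3)Oc3cc(ccc3O)CCc3cccc(c3)O2)c1O | intermediate
26 | CNP0332646.0 | COC1=CC(=O)C2=C(CCc3ccc(cc3)Oc3cc(ccc3O)CCc3cccc(c3)O2)C1=O | target

## Step count and risks

Total step count: 16.
Longest linear sequence: 12 steps (1, 2, 5, 6, 9, 10, 11, 12, 13, 14, 15, 16).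

**Step 15.**
- What may go wrong: intermolecular attack may outrun ring closure and give oligomers, or the carbonate may tautomerise the alkylquinone through its benzylic CH2 before the ring closes.
- Fallback: it sets out from silyl ether 21 and returns to the route at 24, leaving out the isolation of 22. The aryl silyl ether itself serves as a masked nucleophile.
- How it runs: 21 is added slowly to CsF in dry MeCN at high dilution. Phenoxide 23 is then released only as fast as it is consumed, and no carbonate base is present.
- New compounds: this fallback makes no compound outside the list (F0).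

**Step 13.**
- What may go wrong: the deoxychlorination may be unclean, because the HCl set free can strip the silyl ether or cleave the C-5 vinylogous methyl ester, and the chloroiminium salt may attack the electron-rich rings.
- Fallback: it sets out from 20, returns at 21, and separates activation from chloride delivery under acid-free conditions.
- How it runs: Tf2O and 2,6-lutidine in CH2Cl2 at −78 °C should give 5-methoxy-3-R-2-(trifluoromethylsulfonyloxy)-1,4-benzoquinone F1. Lithium chloride in THF then replaces the triflate at C-2 by addition–elimination.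

**Step 12.**
- What may go wrong: site selectivity between the two methoxy groups may be poor, or the TIPS group may be lost in the strong acid.
- Fallback: it sets out from 19 and returns at 20.
- Exhaustive hydrolysis: aqueous NaOH in THF/EtOH followed by acidification removes both methyl groups and the silyl group. This gives 2,5-dihydroxy-3-(2-{4-[2-(benzyloxy)-5-(3-hydroxyphenethyl)phenoxy]phenyl}ethyl)-1,4-benzoquinone F2.
- Selective remethylation: MeOH with catalytic H2SO4 is a vinylogous Fischer esterification that should occur only at the unhindered C-5 hydroxyl. It gives the 2-hydroxy-5-methoxyquinone with free ring-C phenol F3.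
- Resilylation: TIPSCl (1 equiv) and imidazole then silylate the ring-C phenol in preference to the delocalised, weakly nucleophilic hydroxyquinone anion.

## Further compounds

F0 | step 15 | none | none
F1 | step 13 | 5-methoxy-3-R-2-(trifluoromethylsulfonyloxy)-1,4-benzoquinone | COC1=CC(=O)C(OS(=O)(=O)C(F)(F)F)=C(CCc2ccc(cc2)Oc2cc(CCc3cccc(O[Si](C(C)C)(C(C)C)C(C)C)c3)ccc2OCc2ccccc2)C1=O
F2 | step 12 | 2,5-dihydroxy-3-(2-{4-[2-(benzyloxy)-5-(3-hydroxyphenethyl)phenoxy]phenyl}ethyl)-1,4-benzoquinone | OC1=CC(=O)C(O)=C(CCc2ccc(cc2)Oc2cc(CCc3cccc(O)c3)ccc2OCc2ccccc2)C1=O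
F3 | step 12 | 2-hydroxy-5-methoxy-3-(2-{4-[2-(benzyloxy)-5-(3-hydroxyphenethyl)phenoxy]phenyl}ethyl)-1,4-benzoquinone | COC1=CC(=O)C(O)=C(CCc2ccc(cc2)Oc2cc(CCc3cccc(O)c3)ccc2OCc2ccccc2)C1=O
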